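Remark on the chemistry: compounds 4–7 and the transient 12 and 14 are racemic. This is harmless, because their stereocentres disappear when the central ring becomes aromatic; the single stereocentre of 23 is bought with 19.

## Analysis of the target

The target is a para-terphenyl. Its central benzene ring is fully substituted: 4-hydroxyphenyl rings at C3 and C6 and oxygen at C1, C2, C4 and C5. The para oxygens at C1 and C4 carry two different acyl groups, (3S)-3-acetoxybutanoyl at C1 and 3-phenylpropanoyl at C4, while the oxygens at C2 and C5 are free phenols. The only stereocentre is C3 of the butanoate chain (S, bearing the acetoxy group); it is remote from the ring, has no partner to relate to, and is best bought. Sensitive features are: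

- the two aryl esters, each next to a free ortho phenol onto which the acyl group can migrate under base;
- the β-acetoxy ester, which can lose acetic acid to give a crotonate;
- the C2/C5 hydroquinone, which can be oxidised to a quinone.

Apart from the two acyl groups the core is centrosymmetric. The difficulty is therefore not the skeleton but telling four ring oxygens apart: two stay free, and C1–O and C4–O must each receive its own acid. The plan rests on the segment C4(O)–C3(aryl)–C2(O) of the central ring. C3 and C2 can come from an aryl silyloxyalkyne and C4 from a ketene carbonyl, while C1, C6 and C5 come from a cyclobutenone with their oxygen or aryl substituents already attached. A ring made this way has a different tag on every oxygen from the moment it forms.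

## Retrosynthetic reasoning

23 ⇒ 22. The last bonds cut are the two benzyl–oxygen bonds on the outer rings. The outer phenols play no part in the central-ring chemistry, so they are masked from the start. Catalytic hydrogenolysis is neutral, which is what the finished ester/phenol array of 23 needs.

22 ⇒ 21. Next the O–Si bonds at C2 and C5 are cut. Free phenols at these positions are what allows acyl migration, so they stay silylated until both esters are in place. The forward step must remove both silyl groups with fluoride under acidic conditions, so that no phenoxide forms.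

21 ⇒ 18 + 20. The C1 O–acyl bond is cut. The stereocentre arrives ready-made in 20, which comes from 19 by O-acetylation. The more fragile of the two acyl groups goes on last and sees only the two deprotections.

18 ⇒ 17. The O–tert-butyl bond at C1 is cut. This ether is acid-labile and independent of the silyl ethers, benzyl ethers and the aryl ester of 17, so acid can expose C1–O alone.

17 ⇒ 15 + 16. The C4 O–acyl bond is cut. In 15 the C4 oxygen is the only free hydroxyl, so acylation with 16 needs no selectivity.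

15 ⇒ 7 + 10. Three ring bonds are cut: C3–C4, C1–C2 and C4–C5. This is the central disconnection. The alkyne 10 supplies C3 with its aryl group and C2 with its silyloxy group. The cyclobutenone 7 supplies C4 (its carbonyl, which becomes the free phenol), C1 (tert-butoxy), C6 (aryl) and C5 (silyloxy). Cutting here, and not at an aryl–aryl bond, means the four oxygens are differentiated by the ring-forming step itself. The forward reaction must join a vinylketene and an ynol ether in one orientation only.

7 ⇒ 6 ⇒ 4 ⇒ 1 + 2. The silyl ether of 7 comes from alcohol 6. Compound 6 is the product of a carbonyl transposition of 4 through diol 5: reduction of the ketone, then ionisation of the tertiary benzylic carbinol. Compound 4 is the adduct of aryllithium 3 (from 1) with the symmetric squarate 2. The four-membered ring is bought, and its two enol ether oxygens become C1–O and C4–O of the target.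

10 ⇒ 8. The alkyne C≡C–O unit is cut back to the ester carbonyl of 8. One-carbon homologation through ynolate 9, then O-silylation, turns a shelf ester into the ynol ether.

## Alternatives that were turned down

Alternative 1: The central ring is cut at C3–C4 and C6–C1 into two identical arylpyruvate halves. In the forward direction atromentin synthetase would load two molecules of 4-hydroxyphenylpyruvic acid A2 as thioesters and join them head to tail, each benzylic carbon acylating the other half, to release atromentin A1.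
- For: one operation, no protecting groups, and the whole terphenyl skeleton with all four ring oxygens. In steps to the skeleton it clearly beats the chosen route.
- Against: it needs an expressed adenylating enzyme and its nucleotide cofactor, not a bench reagent. More seriously, A1 is centrosymmetric: its ring oxygens are pairwise equivalent, and after reduction it is a hexaphenol. The target then needs two different acyl groups on para oxygens with four phenols left free. That is selectivity among six hydroxyls with no handle, under basic conditions that also let esters migrate.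
- Comparison: the chosen benzannulation is longer, but in 15 each central oxygen is tagged differently (free, tert-butyl, two silyl), which is the actual problem of this target.

Alternative 2: The central ring is cut at C2–C3, a Dieckmann bond. In the forward direction sodium prop-2-en-1-olate A5 opens the lactone carbonyl of the arylpyruvate-derived pyrandione A4. The ring oxygen leaves as the enolate of a benzyl ketone, whose carbon attacks the new allyl ester and closes the carbocycle, written as the mono-O-allyl dihydroxyquinone A3.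
- For: two cheap halves, a simple base-mediated step, and the para-diaryl pattern arises automatically. It probably reaches a terphenylquinone in fewer steps than the chosen route reaches 15.
- Against, on mechanism: a Dieckmann tetrahedral intermediate normally expels its alkoxide. The expected product is then the symmetric dihydroxyquinone, and the allyl tag is lost.
- Against, on structure: even if A3 forms, the allyl group sits on C2–O and distinguishes C2 from C5, the two oxygens that end up as identical free phenols. The oxygens that need different acids, C1 and C4, are the two quinone carbonyls; on reduction they appear together as free phenols beside C5–OH. The differentiation is missing exactly where it is needed.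
- Comparison: the chosen route delivers C1–O and C4–O as tert-butyl ether and free phenol from the ring-forming step.

Alternative 3: The outer rings are disconnected at C1'–C6' and C2'–C3'. In the forward direction the bis(acetaldehyde) A7, on a preformed fully oxygenated central ring, is converted to its bis-enamine. Each enamine carbon adds to but-3-en-2-one A8, and aldol condensation closes the bis(cyclohexenone) A6, which is later dehydrogenated to the two phenol rings.
- For: no aryl–aryl bond formation and no thermal cascade; every reaction is textbook chemistry. In predictability of the individual steps it is stronger than the chosen route, whose key step is untested with this much oxygen.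
- Against: it builds from acyclic carbon the one part of the molecule that can be bought, a 4-oxygenated phenyl ring. A7 needs two aldehyde arms on a benzene whose neighbouring positions are all substituted, which hinders the Michael step. Two stereocentres are made and destroyed. The late aromatisation must spare benzyl and methoxymethyl ethers. Finally, C1–O and C4–O carry the same methoxymethyl group in A6, so the two different esters again need a statistical mono-acylation.
- Comparison: the step count is well above that of the chosen route, which uses the aryl groups as bought and spends its effort on the central ring.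

Key step: step 5

## Route

Step 1
Reactants: 1 1-(benzyloxy)-4-bromobenzene; 2 di-tert-butyl squarate (3,4-di-tert-butoxycyclobut-3-ene-1,2-dione)
Product: 4 rac-4-[4-(benzyloxy)phenyl]-2,3-di-tert-butoxy-4-hydroxycyclobut-2-en-1-one, via aryllithium 3 (not isolated)
Conditions: n-BuLi, THF, −78 °C; then 2, THF, −78 °C; aq. NH4Cl
Reagents that add atoms: none
Why: Bromine–lithium exchange gives 3, which adds 1,2 to one of the two equivalent carbonyl groups of the squarate at low temperature, the standard entry to 4-aryl-4-hydroxycyclobutenones. The symmetry of 2 allows only one adduct, and the new stereocentre is racemic and later erased.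

Step 2
Reactants: 4 rac-4-[4-(benzyloxy)phenyl]-2,3-di-tert-butoxy-4-hydroxycyclobut-2-en-1-one
Product: 6 rac-3-[4-(benzyloxy)phenyl]-2-tert-butoxy-4-hydroxycyclobut-2-en-1-one, via cyclobutenediol 5 (not isolated)
Conditions: NaBH4, CeCl3·7H2O, MeOH/THF, −78 → −40 °C; then 1 M HCl (aq), 0 °C
Reagents that add atoms: none
Why: Luche 1,2-reduction of the vinylogous ester carbonyl gives diol 5. On acidification its tertiary, para-alkoxybenzylic, allylic hydroxyl ionises; the allyl cation is an oxocarbenium ion at the far tert-butoxy carbon and sheds that tert-butyl group, so the carbonyl is transposed (Stork–Danheiser-type transposition), with aryl on C3 and the remaining tert-butoxy group on C2. The secondary carbinol, now α to the ketone, should not ionise in cold dilute acid.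

Step 3
Reactants: 6 rac-3-[4-(benzyloxy)phenyl]-2-tert-butoxy-4-hydroxycyclobut-2-en-1-one
Product: 7 rac-3-[4-(benzyloxy)phenyl]-2-tert-butoxy-4-{[tert-butyl(dimethyl)silyl]oxy}cyclobut-2-en-1-one
Conditions: TBSCl, imidazole, DMF, 0 °C → rt
Reagents that add atoms: tert-butyl(chloro)dimethylsilane, CC(C)(C)[Si](C)(C)Cl
Why: Imidazole-promoted silylation of the only hydroxyl group; the mild base should leave the strained enone and its tert-butyl enol ether untouched.

Step 4
Reactants: 8 ethyl 4-(benzyloxy)benzoate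
Product: 10 {[4-(benzyloxy)phenyl]ethynyloxy}tri(propan-2-yl)silane, via lithium ynolate 9 (not isolated)
Conditions: CH2Br2, LiTMP, THF, −78 °C; LiHMDS; n-BuLi, −78 → 25 °C; then TIPSCl, −78 → 0 °C
Reagents that add atoms: dibromomethane, BrCBr; chlorotri(propan-2-yl)silane, CC(C)[Si](Cl)(C(C)C)C(C)C
Why: Kowalski ester homologation: LiCHBr2 adds to the ester, the resulting dibromo ketone enolate undergoes bromine–lithium exchange and 1,2-aryl shift to ynolate 9. The bulky silyl chloride reacts at oxygen, whereas small silyl chlorides would give silylketenes.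

Step 5
Reactants: 7 rac-3-[4-(benzyloxy)phenyl]-2-tert-butoxy-4-{[tert-butyl(dimethyl)silyl]oxy}cyclobut-2-en-1-one; 10 {[4-(benzyloxy)phenyl]ethynyloxy}tri(propan-2-yl)silane
Product: 15 2,5-bis[4-(benzyloxy)phenyl]-4-tert-butoxy-6-{[tert-butyl(dimethyl)silyl]oxy}-3-{[tri(propan-2-yl)silyl]oxy}phenol, via vinylketene 11 (not isolated), via vinylcyclobutenone 12 (not isolated), via dienylketene 13 (not isolated), via cyclohexadienone 14 (not isolated)
Conditions: PhMe (degassed), 80 → 110 °C, sealed tube
Reagents that add atoms: none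
Why: Heating opens 7 by conrotatory 4π electrocyclic ring opening, the silyloxy group turning outward, to vinylketene 11. The electron-rich alkyne 10 adds to the ketene in a (2+2) cycloaddition: its nucleophilic aryl-bearing carbon bonds to the ketene carbonyl carbon (C3–C4) and its silyloxy-bearing carbon to the tert-butoxy-bearing carbon (C1–C2), giving 12. A second 4π opening, tert-butoxy outward and vinyl inward, gives dienylketene 13, which closes the six-membered ring by thermal disrotatory 6π electrocyclisation (C4–C5) to 14; enolisation then gives phenol 15. The closest known reaction is the Danheiser benzannulation of cyclobutenones with siloxyalkynes to 3-silyloxyphenols. The one selectivity needed is the orientation of the (2+2) step, and the silyloxy group secures it by making the remote alkyne carbon the nucleophile, as in ketene–ynol ether cycloadditions generally. The ring openings are reversible, so a dienylketene of unproductive geometry can close again and reopen. No stereocentre survives, since those of 7, 12 and 14 are lost on aromatisation. Neither aryl group is placed so that it could cyclise onto a ketene, so ring closure onto an arene does not compete.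

Step 6
Reactants: 15 2,5-bis[4-(benzyloxy)phenyl]-4-tert-butoxy-6-{[tert-butyl(dimethyl)silyl]oxy}-3-{[tri(propan-2-yl)silyl]oxy}phenol; 16 3-phenylpropanoyl chloride
Product: 17 2,5-bis[4-(benzyloxy)phenyl]-4-tert-butoxy-6-{[tert-butyl(dimethyl)silyl]oxy}-3-{[tri(propan-2-yl)silyl]oxy}phenyl 3-phenylpropanoate
Conditions: pyridine, DMAP (cat.), CH2Cl2, 0 °C
Reagents that add atoms: none
Why: Acylation of the only free hydroxyl through the acylpyridinium ion (nucleophilic catalysis). Pyridine is too weak a base to form the phenoxide, so the neighbouring silyl group should not shift to the C4 oxygen before the acyl group arrives.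

Step 7
Reactants: 17 2,5-bis[4-(benzyloxy)phenyl]-4-tert-butoxy-6-{[tert-butyl(dimethyl)silyl]oxy}-3-{[tri(propan-2-yl)silyl]oxy}phenyl 3-phenylpropanoate
Product: 18 2,5-bis[4-(benzyloxy)phenyl]-6-{[tert-butyl(dimethyl)silyl]oxy}-4-hydroxy-3-{[tri(propan-2-yl)silyl]oxy}phenyl 3-phenylpropanoate
Conditions: CF3CO2H, Et3SiH, CH2Cl2, 0 °C
Reagents that add atoms: none
Why: Acid cleaves the crowded aryl tert-butyl ether by the SN1 path, and the silane reduces the tert-butyl cation before it can alkylate the electron-rich benzyloxyphenyl rings. Aryl silyl ethers, benzyl ethers and the aryl ester tolerate brief cold trifluoroacetic acid.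

Step 8
Reactants: 19 (3S)-3-hydroxybutanoic acid
Product: 20 (3S)-3-(acetyloxy)butanoic acid
Conditions: AcCl (neat), 0 °C → rt; then H2O
Reagents that add atoms: acetyl chloride, CC(=O)Cl
Why: O-Acetylation of the secondary alcohol under acidic, base-free conditions, so no β-elimination is expected; any mixed anhydride is hydrolysed on work-up. The C–O bond at the stereocentre is not touched, so the S configuration is retained.

Step 9
Reactants: 18 2,5-bis[4-(benzyloxy)phenyl]-6-{[tert-butyl(dimethyl)silyl]oxy}-4-hydroxy-3-{[tri(propan-2-yl)silyl]oxy}phenyl 3-phenylpropanoate; 20 (3S)-3-(acetyloxy)butanoic acid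
Product: 21 3,6-bis[4-(benzyloxy)phenyl]-5-{[tert-butyl(dimethyl)silyl]oxy}-4-[(3-phenylpropanoyl)oxy]-2-{[tri(propan-2-yl)silyl]oxy}phenyl (3S)-3-(acetyloxy)butanoate
Conditions: DCC, DMAP (cat.), CH2Cl2, 0 °C → rt
Reagents that add atoms: none
Why: Steglich esterification of the one free phenol. The stereocentre is β to the carbonyl and cannot epimerise by enolisation; low temperature and only catalytic base are chosen to suppress loss of acetate from the activated acid.

Step 10
Reactants: 21 3,6-bis[4-(benzyloxy)phenyl]-5-{[tert-butyl(dimethyl)silyl]oxy}-4-[(3-phenylpropanoyl)oxy]-2-{[tri(propan-2-yl)silyl]oxy}phenyl (3S)-3-(acetyloxy)butanoate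
Product: 22 3,6-bis[4-(benzyloxy)phenyl]-2,5-dihydroxy-4-[(3-phenylpropanoyl)oxy]phenyl (3S)-3-(acetyloxy)butanoate
Conditions: HF·pyridine, pyridine, THF, 0 °C → rt
Reagents that add atoms: none
Why: Fluoride cleaves both aryl O–Si bonds. The acidic medium keeps the liberated phenols protonated, so the neighbouring acyl groups should not migrate from C1–O to C2–O or from C4–O to C5–O. Esters, acetate and benzyl ethers are inert.

Step 11
Reactants: 22 3,6-bis[4-(benzyloxy)phenyl]-2,5-dihydroxy-4-[(3-phenylpropanoyl)oxy]phenyl (3S)-3-(acetyloxy)butanoate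
Product: 23 2,5-dihydroxy-3,6-bis(4-hydroxyphenyl)-4-[(3-phenylpropanoyl)oxy]phenyl (3S)-3-(acetyloxy)butanoate
Conditions: H2 (1 atm), 10% Pd/C, EtOAc, rt, then work-up under argon
Reagents that add atoms: none
Why: Hydrogenolysis of the two benzyl aryl ethers under neutral conditions; aryl esters, the acetate and the arene rings are not reduced. Air is excluded to protect the C2/C5 hydroquinone.

## Compound list

1 | 1-(benzyloxy)-4-bromobenzene | Brc1ccc(OCc2ccccc2)cc1 | starting material
2 | di-tert-butyl squarate (3,4-di-tert-butoxycyclobut-3-ene-1,2-dione) | CC(C)(C)OC1=C(OC(C)(C)C)C(=O)C1=O | starting material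
3 | [4-(benzyloxy)phenyl]lithium | [Li]c1ccc(OCc2ccccc2)cc1 | intermediate
4 | rac-4-[4-(benzyloxy)phenyl]-2,3-di-tert-butoxy-4-hydroxycyclobut-2-en-1-one | O=C1C(OC(C)(C)C)=C(OC(C)(C)C)C1(O)c1ccc(OCc2ccccc2)cc1 | intermediate
5 | 1-[4-(benzyloxy)phenyl]-2,3-di-tert-butoxycyclobut-2-ene-1,4-diol (racemic, mixture of diastereomers) | OC1C(OC(C)(C)C)=C(OC(C)(C)C)C1(O)c1ccc(OCc2ccccc2)cc1 | intermediate
6 | rac-3-[4-(benzyloxy)phenyl]-2-tert-butoxy-4-hydroxycyclobut-2-en-1-one | O=C1C(OC(C)(C)C)=C(c2ccc(OCc3ccccc3)cc2)C1O | intermediate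
7 | rac-3-[4-(benzyloxy)phenyl]-2-tert-butoxy-4-{[tert-butyl(dimethyl)silyl]oxy}cyclobut-2-en-1-one | O=C1C(OC(C)(C)C)=C(c2ccc(OCc3ccccc3)cc2)C1O[Si](C)(C)C(C)(C)C | intermediate
8 | ethyl 4-(benzyloxy)benzoate | CCOC(=O)c1ccc(OCc2ccccc2)cc1 | starting material
9 | lithium 2-[4-(benzyloxy)phenyl]ethynolate | [Li+].[O-]C#Cc1ccc(OCc2ccccc2)cc1 | intermediate
10 | {[4-(benzyloxy)phenyl]ethynyloxy}tri(propan-2-yl)silane | CC(C)[Si](OC#Cc1ccc(OCc2ccccc2)cc1)(C(C)C)C(C)C | intermediate
11 | (3E)-3-[4-(benzyloxy)phenyl]-2-tert-butoxy-4-{[tert-butyl(dimethyl)silyl]oxy}buta-1,3-dien-1-one | O=C=C(OC(C)(C)C)/C(c1ccc(OCc2ccccc2)cc1)=C/O[Si](C)(C)C(C)(C)C | intermediate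
12 | rac-2-[4-(benzyloxy)phenyl]-4-[(E)-1-[4-(benzyloxy)phenyl]-2-{[tert-butyl(dimethyl)silyl]oxy}ethenyl]-4-tert-butoxy-3-{[tri(propan-2-yl)silyl]oxy}cyclobut-2-en-1-one | O=C1C(c2ccc(OCc3ccccc3)cc2)=C(O[Si](C(C)C)(C(C)C)C(C)C)C1(OC(C)(C)C)/C(c1ccc(OCc2ccccc2)cc1)=C/O[Si](C)(C)C(C)(C)C | intermediate
13 | (3Z,5E)-2,5-bis[4-(benzyloxy)phenyl]-4-tert-butoxy-6-{[tert-butyl(dimethyl)silyl]oxy}-3-{[tri(propan-2-yl)silyl]oxy}hexa-1,3,5-trien-1-one | O=C=C(c1ccc(OCc2ccccc2)cc1)\C(O[Si](C(C)C)(C(C)C)C(C)C)=C(OC(C)(C)C)/C(c1ccc(OCc2ccccc2)cc1)=C/O[Si](C)(C)C(C)(C)C | intermediate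
14 | rac-2,5-bis[4-(benzyloxy)phenyl]-4-tert-butoxy-6-{[tert-butyl(dimethyl)silyl]oxy}-3-{[tri(propan-2-yl)silyl]oxy}cyclohexa-2,4-dien-1-one | O=C1C(c2ccc(OCc3ccccc3)cc2)=C(O[Si](C(C)C)(C(C)C)C(C)C)C(OC(C)(C)C)=C(c2ccc(OCc3ccccc3)cc2)C1O[Si](C)(C)C(C)(C)C | intermediate
15 | 2,5-bis[4-(benzyloxy)phenyl]-4-tert-butoxy-6-{[tert-butyl(dimethyl)silyl]oxy}-3-{[tri(propan-2-yl)silyl]oxy}phenol | Oc1c(-c2ccc(OCc3ccccc3)cc2)c(O[Si](C(C)C)(C(C)C)C(C)C)c(OC(C)(C)C)c(-c2ccc(OCc3ccccc3)cc2)c1O[Si](C)(C)C(C)(C)C | intermediate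
16 | 3-phenylpropanoyl chloride | O=C(Cl)CCc1ccccc1 | starting material
17 | 2,5-bis[4-(benzyloxy)phenyl]-4-tert-butoxy-6-{[tert-butyl(dimethyl)silyl]oxy}-3-{[tri(propan-2-yl)silyl]oxy}phenyl 3-phenylpropanoate | O=C(CCc1ccccc1)Oc1c(-c2ccc(OCc3ccccc3)cc2)c(O[Si](C(C)C)(C(C)C)C(C)C)c(OC(C)(C)C)c(-c2ccc(OCc3ccccc3)cc2)c1O[Si](C)(C)C(C)(C)C | intermediate
18 | 2,5-bis[4-(benzyloxy)phenyl]-6-{[tert-butyl(dimethyl)silyl]oxy}-4-hydroxy-3-{[tri(propan-2-yl)silyl]oxy}phenyl 3-phenylpropanoate | O=C(CCc1ccccc1)Oc1c(-c2ccc(OCc3ccccc3)cc2)c(O[Si](C(C)C)(C(C)C)C(C)C)c(O)c(-c2ccc(OCc3ccccc3)cc2)c1O[Si](C)(C)C(C)(C)C | intermediate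
19 | (3S)-3-hydroxybutanoic acid | C[C@H](O)CC(=O)O | starting material
20 | (3S)-3-(acetyloxy)butanoic acid | CC(=O)O[C@@H](C)CC(=O)O | intermediate
21 | 3,6-bis[4-(benzyloxy)phenyl]-5-{[tert-butyl(dimethyl)silyl]oxy}-4-[(3-phenylpropanoyl)oxy]-2-{[tri(propan-2-yl)silyl]oxy}phenyl (3S)-3-(acetyloxy)butanoate | CC(=O)O[C@@H](C)CC(=O)Oc1c(O[Si](C(C)C)(C(C)C)C(C)C)c(-c2ccc(OCc3ccccc3)cc2)c(OC(=O)CCc2ccccc2)c(O[Si](C)(C)C(C)(C)C)c1-c1ccc(OCc2ccccc2)cc1 | intermediate
22 | 3,6-bis[4-(benzyloxy)phenyl]-2,5-dihydroxy-4-[(3-phenylpropanoyl)oxy]phenyl (3S)-3-(acetyloxy)butanoate | CC(=O)O[C@@H](C)CC(=O)Oc1c(O)c(-c2ccc(OCc3ccccc3)cc2)c(OC(=O)CCc2ccccc2)c(O)c1-c1ccc(OCc2ccccc2)cc1 | intermediate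
23 | 2,5-dihydroxy-3,6-bis(4-hydroxyphenyl)-4-[(3-phenylpropanoyl)oxy]phenyl (3S)-3-(acetyloxy)butanoate | CC(=O)O[C@@H](C)CC(=O)Oc1c(O)c(-c2ccc(O)cc2)c(OC(=O)CCc2ccccc2)c(O)c1-c1ccc(O)cc1 | target

## Step count and least certain steps

Total: 11 steps. Longest linear sequence: 9 steps (1, 2, 3, 5, 6, 7, 9, 10, 11); steps 4 and 8 are side branches.

Step 5 (key step). The most likely failure is that vinylketene 11 is not intercepted. Its ketene carbon is made less electrophilic by the tert-butoxy and silyloxyvinyl donors, so self-reaction or decomposition may outrun the cycloaddition; the final 6π closure to a hexasubstituted ring is also crowded. The fallback gives up the annulation, sets out from 1 (via 3) and returns at 23.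
- Aryllithium 3 is quenched with triisopropyl borate and hydrolysed to [4-(benzyloxy)phenyl]boronic acid F1.
- Tetrabromo-1,4-benzoquinone and sodium benzyloxide give, by twofold addition–elimination, 2,5-bis(benzyloxy)-3,6-dibromocyclohexa-2,5-diene-1,4-dione F2.
- Twofold Suzuki–Miyaura coupling of F2 with F1 (Pd(PPh3)4, K2CO3, dioxane/H2O) gives 2,5-bis(benzyloxy)-3,6-bis[4-(benzyloxy)phenyl]cyclohexa-2,5-diene-1,4-dione F3.
- Na2S2O4 reduces this to 2,5-bis(benzyloxy)-3,6-bis[4-(benzyloxy)phenyl]benzene-1,4-diol F4, whose free hydroxyls are the C1 and C4 oxygens.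
- One equivalent of 16 with pyridine acylates one of the two equivalent hydroxyls to give 2,5-bis(benzyloxy)-3,6-bis[4-(benzyloxy)phenyl]-4-hydroxyphenyl 3-phenylpropanoate F5. This step is statistical, and unreacted F4 is recycled.
- DCC/DMAP with 20 gives 2,5-bis(benzyloxy)-3,6-bis[4-(benzyloxy)phenyl]-4-[(3-phenylpropanoyl)oxy]phenyl (3S)-3-(acetyloxy)butanoate F6, and hydrogenolysis (H2, Pd/C) of all four benzyl ethers gives 23.

This fallback trades the built-in differentiation of C1–O and C4–O for one statistical acylation.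

Step 2. The most likely failure is over-ionisation: after the transposition the secondary carbinol of 6 may also ionise and lose the second tert-butoxy group, leading to an aryl cyclobutenedione, or the tert-butyl enol ether may be cleaved by the acid. The fallback reverses the order of hydride and aryl addition, so that the secondary oxygen is already silylated when acid is applied. It sets out from 2 and 3 and returns at 7.
- LiAlH(OtBu)3 (THF, −78 °C) reduces one carbonyl of 2 to rac-2,3-di-tert-butoxy-4-hydroxycyclobut-2-en-1-one F7.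
- TBSCl/imidazole gives rac-2,3-di-tert-butoxy-4-{[tert-butyl(dimethyl)silyl]oxy}cyclobut-2-en-1-one F8.
- Aryllithium 3 adds to the remaining carbonyl to give 1-[4-(benzyloxy)phenyl]-2,3-di-tert-butoxy-4-{[tert-butyl(dimethyl)silyl]oxy}cyclobut-2-en-1-ol F9, whose tertiary carbinol ionises on mildly acidic work-up and gives 7 directly.

Step 6. The most likely failure is a 1,2 shift of the tert-butyldimethylsilyl group from the C5 oxygen to the neighbouring free C4 oxygen, during the hot annulation or before acylation, which would put the acyl group on the wrong oxygen. The fallback carries the C5 oxygen under the much less mobile triisopropylsilyl group. It sets out from 6 and returns at 22.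
- TIPSOTf/2,6-lutidine gives rac-3-[4-(benzyloxy)phenyl]-2-tert-butoxy-4-{[tri(propan-2-yl)silyl]oxy}cyclobut-2-en-1-one F10.
- Annulation with 10 as in step 5 gives 2,5-bis[4-(benzyloxy)phenyl]-4-tert-butoxy-3,6-bis{[tri(propan-2-yl)silyl]oxy}phenol F11.
- Acylation with 16 gives 2,5-bis[4-(benzyloxy)phenyl]-4-tert-butoxy-3,6-bis{[tri(propan-2-yl)silyl]oxy}phenyl 3-phenylpropanoate F12.
- Acid cleavage of the tert-butyl ether gives 2,5-bis[4-(benzyloxy)phenyl]-4-hydroxy-3,6-bis{[tri(propan-2-yl)silyl]oxy}phenyl 3-phenylpropanoate F13.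
- Esterification with 20 gives 3,6-bis[4-(benzyloxy)phenyl]-4-[(3-phenylpropanoyl)oxy]-2,5-bis{[tri(propan-2-yl)silyl]oxy}phenyl (3S)-3-(acetyloxy)butanoate F14, and HF·pyridine gives 22.

Step 9. The most likely failure is β-elimination of acetic acid from the activated acid, giving a crotonate, which competes because acylation of a phenol flanked by a bulky silyl ether and an aryl ring is slow. The fallback builds the side chain on the phenol without a carbodiimide-activated β-acetoxy acid. It sets out from 18 and returns at 21.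
- Heating 18 with 2,2,6-trimethyl-4H-1,3-dioxin-4-one in toluene (acetylketene, base-free) gives 3,6-bis[4-(benzyloxy)phenyl]-5-{[tert-butyl(dimethyl)silyl]oxy}-4-[(3-phenylpropanoyl)oxy]-2-{[tri(propan-2-yl)silyl]oxy}phenyl 3-oxobutanoate F15.
- Noyori hydrogenation of the β-keto ester (H2, RuCl2[(S)-BINAP], EtOH/CH2Cl2) sets the S carbinol by catalyst control and gives 3,6-bis[4-(benzyloxy)phenyl]-5-{[tert-butyl(dimethyl)silyl]oxy}-4-[(3-phenylpropanoyl)oxy]-2-{[tri(propan-2-yl)silyl]oxy}phenyl (3S)-3-hydroxybutanoate F16. Benzyl ethers survive this catalyst.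
- Ac2O/pyridine gives 21.

## Further compounds

F1 | step 5 | [4-(benzyloxy)phenyl]boronic acid | OB(O)c1ccc(OCc2ccccc2)cc1
F2 | step 5 | 2,5-bis(benzyloxy)-3,6-dibromocyclohexa-2,5-diene-1,4-dione | O=C1C(OCc2ccccc2)=C(Br)C(=O)C(OCc2ccccc2)=C1Br
F3 | step 5 | 2,5-bis(benzyloxy)-3,6-bis[4-(benzyloxy)phenyl]cyclohexa-2,5-diene-1,4-dione | O=C1C(OCc2ccccc2)=C(c2ccc(OCc3ccccc3)cc2)C(=O)C(OCc2ccccc2)=C1c1ccc(OCc2ccccc2)cc1
F4 | step 5 | 2,5-bis(benzyloxy)-3,6-bis[4-(benzyloxy)phenyl]benzene-1,4-diol | Oc1c(OCc2ccccc2)c(-c2ccc(OCc3ccccc3)cc2)c(O)c(OCc2ccccc2)c1-c1ccc(OCc2ccccc2)cc1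
F5 | step 5 | 2,5-bis(benzyloxy)-3,6-bis[4-(benzyloxy)phenyl]-4-hydroxyphenyl 3-phenylpropanoate | O=C(CCc1ccccc1)Oc1c(OCc2ccccc2)c(-c2ccc(OCc3ccccc3)cc2)c(O)c(OCc2ccccc2)c1-c1ccc(OCc2ccccc2)cc1
F6 | step 5 | 2,5-bis(benzyloxy)-3,6-bis[4-(benzyloxy)phenyl]-4-[(3-phenylpropanoyl)oxy]phenyl (3S)-3-(acetyloxy)butanoate | CC(=O)O[C@@H](C)CC(=O)Oc1c(OCc2ccccc2)c(-c2ccc(OCc3ccccc3)cc2)c(OC(=O)CCc2ccccc2)c(OCc2ccccc2)c1-c1ccc(OCc2ccccc2)cc1
F7 | step 2 | rac-2,3-di-tert-butoxy-4-hydroxycyclobut-2-en-1-one | O=C1C(OC(C)(C)C)=C(OC(C)(C)C)C1O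
F8 | step 2 | rac-2,3-di-tert-butoxy-4-{[tert-butyl(dimethyl)silyl]oxy}cyclobut-2-en-1-one | O=C1C(OC(C)(C)C)=C(OC(C)(C)C)C1O[Si](C)(C)C(C)(C)C
F9 | step 2 | 1-[4-(benzyloxy)phenyl]-2,3-di-tert-butoxy-4-{[tert-butyl(dimethyl)silyl]oxy}cyclobut-2-en-1-ol (racemic, mixture of diastereomers) | OC1(c2ccc(OCc3ccccc3)cc2)C(OC(C)(C)C)=C(OC(C)(C)C)C1O[Si](C)(C)C(C)(C)C
F10 | step 6 | rac-3-[4-(benzyloxy)phenyl]-2-tert-butoxy-4-{[tri(propan-2-yl)silyl]oxy}cyclobut-2-en-1-one | O=C1C(OC(C)(C)C)=C(c2ccc(OCc3ccccc3)cc2)C1O[Si](C(C)C)(C(C)C)C(C)C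
F11 | step 6 | 2,5-bis[4-(benzyloxy)phenyl]-4-tert-butoxy-3,6-bis{[tri(propan-2-yl)silyl]oxy}phenol | Oc1c(-c2ccc(OCc3ccccc3)cc2)c(O[Si](C(C)C)(C(C)C)C(C)C)c(OC(C)(C)C)c(-c2ccc(OCc3ccccc3)cc2)c1O[Si](C(C)C)(C(C)C)C(C)C
F12 | step 6 | 2,5-bis[4-(benzyloxy)phenyl]-4-tert-butoxy-3,6-bis{[tri(propan-2-yl)silyl]oxy}phenyl 3-phenylpropanoate | O=C(CCc1ccccc1)Oc1c(-c2ccc(OCc3ccccc3)cc2)c(O[Si](C(C)C)(C(C)C)C(C)C)c(OC(C)(C)C)c(-c2ccc(OCc3ccccc3)cc2)c1O[Si](C(C)C)(C(C)C)C(C)C
F13 | step 6 | 2,5-bis[4-(benzyloxy)phenyl]-4-hydroxy-3,6-bis{[tri(propan-2-yl)silyl]oxy}phenyl 3-phenylpropanoate | O=C(CCc1ccccc1)Oc1c(-c2ccc(OCc3ccccc3)cc2)c(O[Si](C(C)C)(C(C)C)C(C)C)c(O)c(-c2ccc(OCc3ccccc3)cc2)c1O[Si](C(C)C)(C(C)C)C(C)C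
F14 | step 6 | 3,6-bis[4-(benzyloxy)phenyl]-4-[(3-phenylpropanoyl)oxy]-2,5-bis{[tri(propan-2-yl)silyl]oxy}phenyl (3S)-3-(acetyloxy)butanoate | CC(=O)O[C@@H](C)CC(=O)Oc1c(O[Si](C(C)C)(C(C)C)C(C)C)c(-c2ccc(OCc3ccccc3)cc2)c(OC(=O)CCc2ccccc2)c(O[Si](C(C)C)(C(C)C)C(C)C)c1-c1ccc(OCc2ccccc2)cc1
F15 | step 9 | 3,6-bis[4-(benzyloxy)phenyl]-5-{[tert-butyl(dimethyl)silyl]oxy}-4-[(3-phenylpropanoyl)oxy]-2-{[tri(propan-2-yl)silyl]oxy}phenyl 3-oxobutanoate | CC(=O)CC(=O)Oc1c(O[Si](C(C)C)(C(C)C)C(C)C)c(-c2ccc(OCc3ccccc3)cc2)c(OC(=O)CCc2ccccc2)c(O[Si](C)(C)C(C)(C)C)c1-c1ccc(OCc2ccccc2)cc1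
F16 | step 9 | 3,6-bis[4-(benzyloxy)phenyl]-5-{[tert-butyl(dimethyl)silyl]oxy}-4-[(3-phenylpropanoyl)oxy]-2-{[tri(propan-2-yl)silyl]oxy}phenyl (3S)-3-hydroxybutanoate | C[C@H](O)CC(=O)Oc1c(O[Si](C(C)C)(C(C)C)C(C)C)c(-c2ccc(OCc3ccccc3)cc2)c(OC(=O)CCc2ccccc2)c(O[Si](C)(C)C(C)(C)C)c1-c1ccc(OCc2ccccc2)cc1
A1 | alternative 1 | atromentin (2,5-dihydroxy-3,6-bis(4-hydroxyphenyl)cyclohexa-2,5-diene-1,4-dione) | O=C1C(O)=C(c2ccc(O)cc2)C(=O)C(O)=C1c1ccc(O)cc1
A2 | alternative 1 | 3-(4-hydroxyphenyl)-2-oxopropanoic acid (4-hydroxyphenylpyruvic acid) | O=C(O)C(=O)Cc1ccc(O)cc1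
A3 | alternative 2 | 2-(allyloxy)-3,6-bis[4-(benzyloxy)phenyl]-5-hydroxycyclohexa-2,5-diene-1,4-dione | O=C1C(OCC=C)=C(c2ccc(OCc3ccccc3)cc2)C(=O)C(O)=C1c1ccc(OCc2ccccc2)cc1
A4 | alternative 2 | (6Z)-4-[4-(benzyloxy)phenyl]-6-{[4-(benzyloxy)phenyl]methylidene}-3-hydroxy-2H-pyran-2,5(6H)-dione | O=C1O/C(=C\c2ccc(OCc3ccccc3)cc2)C(=O)C(c2ccc(OCc3ccccc3)cc2)=C1O
A5 | alternative 2 | sodium prop-2-en-1-olate | [Na+].[O-]CC=C
A6 | alternative 3 | 4,4'-[2,5-bis(benzyloxy)-3,6-bis(methoxymethoxy)-1,4-phenylene]bis(cyclohex-2-en-1-one), mixture of diastereomers | O=C1C=CC(CC1)c1c(OCOC)c(OCc2ccccc2)c(C2C=CC(=O)CC2)c(OCOC)c1OCc1ccccc1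
A7 | alternative 3 | 2,2'-[2,5-bis(benzyloxy)-3,6-bis(methoxymethoxy)-1,4-phenylene]diacetaldehyde | O=CCc1c(OCOC)c(OCc2ccccc2)c(CC=O)c(OCOC)c1OCc1ccccc1
A8 | alternative 3 | but-3-en-2-one | CC(=O)C=C
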